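## Retrosynthetic overview

1. Target 10 ⇐ 8: global O-deprotection (four methyl ethers, one ester); the axis is not touched.
2. 8 ⇐ 7: atroposelective reductive O-acylation of a stereolabile extended quinone; forming the acyl C–O bond at O1 aromatises the quinoid core and fixes the C4–C4′ axis (key step).
3. 7 ⇐ 2 × 5: oxidative para,para-dimerisation with over-oxidation; the C4–C4′ bond is made as a quinoid double bond with no stereochemical demand.
4. 5 ⇐ 1 + 2: Michael–Claisen annulation builds the acetyl/methyl-bearing ring of each naphthalene onto the commercial orsellinate ring; no other ring is formed.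

Assumption: the SMILES has no stereodescriptor and the only stereoelement is the configurationally stable C4–C4′ biaryl axis, so the single enantiomer is taken as the (M)-atropisomer (the (P)-form follows with the enantiomeric catalyst); SMILES cannot express this axis, so the strings carry no axis descriptor.

Locants follow the monomer numbering: C1–OH, C2–acetyl, C3–CH3, C4 = biaryl carbon, C6/C8 oxygens.

## Route

Step 1
Reactants: 1 methyl 2,4-dimethoxy-6-methylbenzoate; 2 (E)-4-methoxypent-3-en-2-one
Product: 5 1-(1-hydroxy-6,8-dimethoxy-3-methylnaphthalen-2-yl)ethan-1-one, via lithiated toluate 3 (not isolated), via methoxytetralone adduct 4 (not isolated)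
Conditions: LiN(iPr)2 (2.5 equiv, commercial solution), THF, −78 °C; then 2, −78 °C → rt; aq. HCl, rt
Reagents that add atoms: none
Why: Staunton–Weinreb (Michael–Claisen) annulation: the laterally lithiated toluate 3 adds 1,4 to the vinylogous ester 2, the enolate closes onto the neighbouring ester to give 4, and acid-promoted loss of methanol with enolisation aromatises the new ring, so no stereocentre survives.

Step 2
Reactants: 5 1-(1-hydroxy-6,8-dimethoxy-3-methylnaphthalen-2-yl)ethan-1-one (2 equiv)
Product: 7 2,2′-diacetyl-6,6′,8,8′-tetramethoxy-3,3′-dimethyl-1H,1′H-[4,4′-binaphthalenylidene]-1,1′-dione (extended quinone), via racemic binaphthol 6 (not isolated)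
Conditions: Ag2O (1.5 equiv per 5), Et3N (0.2 equiv), CH2Cl2, rt, dark; filter through Celite
Reagents that add atoms: none
Why: Oxidative phenol coupling: the naphthoxyl radical of 5 carries its spin at C4 (C2 is blocked by the acetyl group), para,para-coupling gives binaphthol 6, which is more easily oxidised than 5 and is taken on by the excess oxidant to the extended quinone, as known for 2-substituted 1-naphthols; the C4=C4′ bond of 7 is stereolabile, so nothing has to be controlled here.

Step 3
Reactants: 7 2,2′-diacetyl-6,6′,8,8′-tetramethoxy-3,3′-dimethyl-1H,1′H-[4,4′-binaphthalenylidene]-1,1′-dione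
Product: 8 (M)-2,2′-diacetyl-1′-hydroxy-6,6′,8,8′-tetramethoxy-3,3′-dimethyl-[4,4′-binaphthalen]-1-yl 2-methylpropanoate
Conditions: 2-methylpropanal (1.1 equiv), cis-2-mesityl-5a,10b-dihydro-4H,6H-indeno[2,1-b][1,2,4]triazolo[4,3-d][1,4]oxazin-2-ium chloride (10 mol%, single enantiomer of the sense that gives 8), iPr2NEt (20 mol%), 4 Å MS, toluene/CH2Cl2, −20 °C → rt, argon
Reagents that add atoms: 2-methylpropanal, CC(C)C=O
Why: Proposed new method: atroposelective reductive O-acylation of a stereolabile extended quinone. The P- and M-twisted (and E/Z) forms of 7 are expected to interconvert quickly about the overcrowded quinoid C4=C4′ bond. The chiral Breslow intermediate from the aldehyde attacks the C1 carbonyl oxygen, because every quinoid carbon is fully substituted and C-attack is blocked. As the C–O bond forms, the ring aromatises and C4=C4′ becomes the locked biaryl axis, so the C–O bond-forming transition state selects one twist sense (dynamic kinetic asymmetric transformation). Collapse of the tetrahedral adduct releases the carbene and ester 8. Any binaphtholate formed by outer-sphere electron transfer stays stereolabile through electron exchange with remaining 7 until the chiral acyl azolium acylates it, while 8 can no longer reach the quinone oxidation level and keeps its axis. Closest known reaction types: carbene-catalysed mono-O-acylation of 1,4-naphthoquinones by aldehydes and carbene-catalysed atroposelective acylation of biaryl phenols.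

Step 4
Reactants: 8 (M)-2,2′-diacetyl-1′-hydroxy-6,6′,8,8′-tetramethoxy-3,3′-dimethyl-[4,4′-binaphthalen]-1-yl 2-methylpropanoate
Product: 10 (M)-1,1′-(1,1′,6,6′,8,8′-hexahydroxy-3,3′-dimethyl-[4,4′-binaphthalene]-2,2′-diyl)di(ethan-1-one), via pentahydroxy monoester 9 (not isolated)
Conditions: BBr3 (12 equiv), CH2Cl2, −78 °C → rt; then MeOH, 50 °C; aqueous work-up under argon
Reagents that add atoms: none
Why: BBr3 ether cleavage removes the four methyl groups to give 9, the HBr/MeOH formed at the quench transesterifies the activated aryl ester, and the biaryl axis (2,2′-dimethyl-1,1′-binaphthyl type) does not rotate under these conditions, so the configuration set in step 3 is kept.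

## Compound list

1 | methyl 2,4-dimethoxy-6-methylbenzoate | COC(=O)c1c(C)cc(OC)cc1OC | starting material
2 | (E)-4-methoxypent-3-en-2-one | CO/C(C)=C/C(C)=O | starting material
3 | [3,5-dimethoxy-2-(methoxycarbonyl)phenyl]methyllithium | COC(=O)c1c(C[Li])cc(OC)cc1OC | intermediate (not isolated)
4 | 2-acetyl-3,6,8-trimethoxy-3-methyl-3,4-dihydronaphthalen-1(2H)-one (racemic diastereomer mixture, present as its enolate) | CC(=O)C1C(C)(OC)Cc2cc(OC)cc(OC)c2C1=O | intermediate (not isolated)
5 | 1-(1-hydroxy-6,8-dimethoxy-3-methylnaphthalen-2-yl)ethan-1-one | CC(=O)c1c(C)cc2cc(OC)cc(OC)c2c1O | intermediate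
6 | rac-1,1′-(1,1′-dihydroxy-6,6′,8,8′-tetramethoxy-3,3′-dimethyl-[4,4′-binaphthalene]-2,2′-diyl)di(ethan-1-one) | CC(=O)c1c(C)c(-c2c(C)c(C(C)=O)c(O)c3c(OC)cc(OC)cc23)c2cc(OC)cc(OC)c2c1O | intermediate (not isolated)
7 | 2,2′-diacetyl-6,6′,8,8′-tetramethoxy-3,3′-dimethyl-1H,1′H-[4,4′-binaphthalenylidene]-1,1′-dione (E/Z and twist forms interconvert; no fixed stereochemistry) | CC(=O)C1=C(C)C(=C2C(C)=C(C(C)=O)C(=O)c3c(OC)cc(OC)cc32)c2cc(OC)cc(OC)c2C1=O | intermediate
8 | (M)-2,2′-diacetyl-1′-hydroxy-6,6′,8,8′-tetramethoxy-3,3′-dimethyl-[4,4′-binaphthalen]-1-yl 2-methylpropanoate | CC(=O)c1c(C)c(-c2c(C)c(C(C)=O)c(O)c3c(OC)cc(OC)cc23)c2cc(OC)cc(OC)c2c1OC(=O)C(C)C | intermediate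
9 | (M)-2,2′-diacetyl-1′,6,6′,8,8′-pentahydroxy-3,3′-dimethyl-[4,4′-binaphthalen]-1-yl 2-methylpropanoate | CC(=O)c1c(C)c(-c2c(C)c(C(C)=O)c(O)c3c(O)cc(O)cc23)c2cc(O)cc(O)c2c1OC(=O)C(C)C | intermediate (not isolated)
10 | (M)-1,1′-(1,1′,6,6′,8,8′-hexahydroxy-3,3′-dimethyl-[4,4′-binaphthalene]-2,2′-diyl)di(ethan-1-one) | CC(=O)c1c(C)c(-c2c(C)c(C(C)=O)c(O)c3c(O)cc(O)cc23)c2cc(O)cc(O)c2c1O | target

## Step count and risks

Total steps: 4. Longest linear sequence: 4.

Steps most likely to fail:

1. Step 3 (new method). The acylated oxygen is para to the axis, so the catalyst must sense the twist of the distal naphthalenone. Enantioselectivity may be modest, and an outer-sphere electron-transfer pathway could give racemic material. The sense of induction must be assigned by ECD or X-ray, and the catalyst antipode and N-aryl group chosen accordingly; 8 can be enriched by crystallisation. Fallback with known chemistry, setting out from 7 and coming back at 10: reduce 7 with Na2S2O4 (EtOAc/H2O) to racemic 6. Acylate both naphthols with (1R,2S,5R)-menthyl chloroformate (CC(C)[C@@H]1CC[C@@H](C)C[C@H]1OC(Cl)=O; Et3N, DMAP, CH2Cl2). Separate the diastereomers by chromatography or crystallisation into the (M)-bis(menthyl carbonate) F1 and the (P)-bis(menthyl carbonate) F2, which is set aside. Methanolyse F1 (K2CO3, MeOH, argon) to the (M)-tetramethoxybinaphthol F3, then demethylate with BBr3 as in step 4 to reach 10.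

2. Step 2. Coupling could occur at C5 or C7 of the dimethoxy ring or through oxygen, and the hindered, hydrogen-bonded naphthol may oxidise slowly or stop at 6. Fallback, setting out from 5 and coming back at 6, which Ag2O then oxidises to 7 as in the second half of step 2: brominate 5 para to the hydroxyl (NBS, MeCN, 0 °C) to the 4-bromonaphthol F4. Convert half of it with B2pin2, PdCl2(dppf) and KOAc (dioxane, 90 °C) into the 4-pinacolboronate F5. Join F4 and F5 by Suzuki–Miyaura coupling (Pd(OAc)2, SPhos, K3PO4, toluene/H2O, 100 °C) to racemic 6.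

3. Step 1. The toluate anion may deprotonate the enolisable acceptor instead of adding to its hindered β-carbon. Fallback, setting out from 1 and coming back at 5: run the same Michael–Claisen annulation of lithiated 1 with the more electrophilic (E)-pent-3-en-2-one (LiN(iPr)2, THF, −78 °C) to the 2-acetyl-3-methyltetralone F6. Dehydrogenate this β-diketone with DDQ (1.05 equiv, dioxane, rt → 60 °C) to 5.

## Further compounds

F1 | step 3 | (M)-2,2′-diacetyl-6,6′,8,8′-tetramethoxy-3,3′-dimethyl-[4,4′-binaphthalene]-1,1′-diyl bis[(1R,2S,5R)-2-isopropyl-5-methylcyclohexyl] dicarbonate | CC(=O)c1c(C)c(-c2c(C)c(C(C)=O)c(OC(=O)O[C@@H]3C[C@H](C)CC[C@H]3C(C)C)c3c(OC)cc(OC)cc23)c2cc(OC)cc(OC)c2c1OC(=O)O[C@@H]1C[C@H](C)CC[C@H]1C(C)C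
F2 | step 3 | (P)-2,2′-diacetyl-6,6′,8,8′-tetramethoxy-3,3′-dimethyl-[4,4′-binaphthalene]-1,1′-diyl bis[(1R,2S,5R)-2-isopropyl-5-methylcyclohexyl] dicarbonate (axis diastereomer of F1; same string because the axis is not encoded) | CC(=O)c1c(C)c(-c2c(C)c(C(C)=O)c(OC(=O)O[C@@H]3C[C@H](C)CC[C@H]3C(C)C)c3c(OC)cc(OC)cc23)c2cc(OC)cc(OC)c2c1OC(=O)O[C@@H]1C[C@H](C)CC[C@H]1C(C)C
F3 | step 3 | (M)-1,1′-(1,1′-dihydroxy-6,6′,8,8′-tetramethoxy-3,3′-dimethyl-[4,4′-binaphthalene]-2,2′-diyl)di(ethan-1-one) | CC(=O)c1c(C)c(-c2c(C)c(C(C)=O)c(O)c3c(OC)cc(OC)cc23)c2cc(OC)cc(OC)c2c1O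
F4 | step 2 | 1-(4-bromo-1-hydroxy-6,8-dimethoxy-3-methylnaphthalen-2-yl)ethan-1-one | CC(=O)c1c(C)c(Br)c2cc(OC)cc(OC)c2c1O
F5 | step 2 | 1-[1-hydroxy-6,8-dimethoxy-3-methyl-4-(4,4,5,5-tetramethyl-1,3,2-dioxaborolan-2-yl)naphthalen-2-yl]ethan-1-one | CC(=O)c1c(C)c(B2OC(C)(C)C(C)(C)O2)c2cc(OC)cc(OC)c2c1O
F6 | step 1 | rac-2-acetyl-6,8-dimethoxy-3-methyl-3,4-dihydronaphthalen-1(2H)-one (diastereomer mixture, enolised) | CC(=O)C1C(C)Cc2cc(OC)cc(OC)c2C1=O
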